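**Retrosynthetic overview**

1. Numbering follows the 1H-isochromene core (C1, O2, C3, C4, C4a, C5–C8, C8a); ring A is the 2H-pyran, ring B the cyclohexenone. After a last phenol desilylation, ring B is opened at C6–C7 as a retro reductive aldol, giving a monocyclic 2H-pyran with a CH2CHO arm on C4a and a 2-aroyloxy enone, C8(=O)–C7(=CH2)–OCOAr, on C8a.
2. Enabling feature: ring B holds the aldol retron O=C8–C7–C6(OH), and the quaternary C7 carries a methyl group beside its ester oxygen. Its enolate can therefore be generated regiospecifically by hydride addition to an exocyclic C7=CH2, and the hindered tertiary aryl ester enters as the enol ester of a 1,2-diketone instead of by acylation of a tertiary alcohol.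
3. The enol ester comes from a C8/C7 1,2-diketone and the aroyl chloride (from 2,4-dihydroxy-6-methylbenzaldehyde). The diketone comes from an acetyl anion equivalent and a bicyclic lactone in which ring A is fused to a δ-lactone (C8 as lactone carbonyl, C6 as its alkoxy carbon).
4. That lactone comes from dihydropyran-2,4-dione by chloroformylation, Sonogashira coupling with (E)-pent-3-en-1-yne and Ph3PAuNTf2-catalysed 6-endo cyclisation with hydride transfer. The lactone ring fixes the geometry of the tetrasubstituted C4a=C8a alkene.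
5. Order of ring formation: ring A (step 7), then ring B with both stereocentres (step 13); the template lactone ring is opened in step 8.

Key step: step 13

Assumption: (E)-pent-3-en-1-yne is bought as the pure E isomer, and the monocyclic 3-acyl-2H-pyrans between the lactone opening and the key step are taken to rest in the closed pyran form, which the push–pull conjugation from O2 to the C8 carbonyl should favour over the valence-isomeric dienone.

**Route**

Step 1
Reactants: 1 2,4-dihydroxy-6-methylbenzaldehyde
Product: 2 2-hydroxy-6-methyl-4-(triisopropylsilyloxy)benzaldehyde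
Conditions: TIPSCl (1.05 equiv), imidazole, CH2Cl2, 0 °C
Reagents that add atoms: chlorotriisopropylsilane, CC(C)[Si](Cl)(C(C)C)C(C)C
Why: Phenol silylation should be selective for the 4-OH, which is unhindered and the more acidic, whereas the 2-OH is held in a hydrogen bond to the aldehyde.

Step 2
Reactants: 2 2-hydroxy-6-methyl-4-(triisopropylsilyloxy)benzaldehyde
Product: 3 2-methoxy-6-methyl-4-(triisopropylsilyloxy)benzaldehyde
Conditions: MeI, Ag2O, MeCN, 40 °C, dark
Reagents that add atoms: iodomethane, CI
Why: Williamson-type O-methylation of the remaining chelated phenol under neutral Ag2O conditions should spare the base-labile para-formyl aryl silyl ether.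

Step 3
Reactants: 3 2-methoxy-6-methyl-4-(triisopropylsilyloxy)benzaldehyde
Product: 4 2-methoxy-6-methyl-4-(triisopropylsilyloxy)benzoic acid
Conditions: NaClO2, NaH2PO4, 2-methyl-2-butene, t-BuOH/H2O, 0 °C to rt
Reagents that add atoms: sodium chlorite, [Na+].[O-]Cl=O
Why: Pinnick oxidation should convert the hindered aryl aldehyde to the acid at buffered pH, with the alkene scavenger removing HOCl before it chlorinates the electron-rich ring.

Step 4
Reactants: 4 2-methoxy-6-methyl-4-(triisopropylsilyloxy)benzoic acid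
Product: 5 2-methoxy-6-methyl-4-(triisopropylsilyloxy)benzoyl chloride
Conditions: (COCl)2, DMF (cat.), CH2Cl2, 0 °C to rt; evaporation, used crude
Reagents that add atoms: oxalyl chloride, O=C(Cl)C(=O)Cl
Why: Acid chloride formation through the catalytic chloroiminium species should proceed under conditions short and mild enough for the aryl silyl ether.

Step 5
Reactants: 6 dihydro-2H-pyran-2,4(3H)-dione
Product: 8 4-chloro-2-oxo-5,6-dihydro-2H-pyran-3-carbaldehyde, via iminium chloride 7 (not isolated)
Conditions: POCl3, DMF, CH2Cl2, 0 to 40 °C; then ice, aq. NaOAc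
Reagents that add atoms: N,N-dimethylformamide, CN(C)C=O; phosphoryl chloride, O=P(Cl)(Cl)Cl; water, O
Why: Vilsmeier–Haack chloroformylation of the enolised β-keto lactone should formylate the doubly activated C3 and exchange the enol OH for chloride, giving a β-chlorovinyl aldehyde whose ring fixes the cis relation of the future C8 acyl and C5 methylene.

Step 6
Reactants: 8 4-chloro-2-oxo-5,6-dihydro-2H-pyran-3-carbaldehyde; 9 (E)-pent-3-en-1-yne
Product: 10 2-oxo-4-[(E)-pent-3-en-1-ynyl]-5,6-dihydro-2H-pyran-3-carbaldehyde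
Conditions: PdCl2(PPh3)2 (2 mol%), CuI (4 mol%), Et3N, THF, 0 °C to rt
Reagents that add atoms: none
Why: Sonogashira coupling at the doubly activated vinyl chloride (a vinylogous acid chloride) should proceed at or below room temperature with the E-propenyl unit unchanged.

Step 7
Reactants: 10 2-oxo-4-[(E)-pent-3-en-1-ynyl]-5,6-dihydro-2H-pyran-3-carbaldehyde
Product: 11 6-[(E)-prop-1-enyl]-3,4-dihydro-1H,8H-pyrano[3,4-c]pyran-1-one (ring A fused through C4a=C8a to the δ-lactone)
Conditions: Ph3PAuNTf2 (3 mol%), diethyl 2,6-dimethyl-1,4-dihydropyridine-3,5-dicarboxylate (1.2 equiv), CH2Cl2, 0 °C to rt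
Reagents that add atoms: none
Why: Domino cycloisomerisation–transfer hydrogenation, as known for 2-alkynylbenzaldehydes and 2-alkynylcycloalkenecarbaldehydes: the aldehyde oxygen attacks the alkyne activated by the Ph3PAu cation 6-endo to give an aromatic pyrylium (which secures 6-endo over 5-exo closure), and the Hantzsch ester delivers hydride to the unsubstituted, most electrophilic C1.

Step 8
Reactants: 11 6-[(E)-prop-1-enyl]-3,4-dihydro-1H,8H-pyrano[3,4-c]pyran-1-one
Product: 13 1-{4-(2-hydroxyethyl)-6-[(E)-prop-1-enyl]-2H-pyran-3-yl}propane-1,2-dione, via ethoxyvinyl ketone 12 (not isolated)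
Conditions: ethyl vinyl ether, t-BuLi, THF, −78 to 0 °C; then 11, −78 °C; then 1 M aq. HCl, THF, 0 °C to rt
Reagents that add atoms: 1-ethoxyvinyllithium (from ethyl vinyl ether, C=COCC), [Li]C(=C)OCC; water, O
Why: Addition of an acetyl anion equivalent to the lactone carbonyl should stop after one addition because the ketone released is a deactivated, doubly vinylogous ester carbonyl, and dilute acid then hydrolyses the ethoxyvinyl group to the 1,2-diketone while the push–pull ring enol ether is expected to survive.

Step 9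
Reactants: 13 1-{4-(2-hydroxyethyl)-6-[(E)-prop-1-enyl]-2H-pyran-3-yl}propane-1,2-dione
Product: 14 1-{6-[(E)-prop-1-enyl]-4-[2-(triethylsilyloxy)ethyl]-2H-pyran-3-yl}propane-1,2-dione
Conditions: TESCl, imidazole, CH2Cl2, 0 °C
Reagents that add atoms: chlorotriethylsilane, CC[Si](Cl)(CC)CC
Why: Silylation of the primary alcohol (through the open-chain form if any hemiketal is present) masks the only competing nucleophile for the acylation that follows.

Step 10
Reactants: 14 1-{6-[(E)-prop-1-enyl]-4-[2-(triethylsilyloxy)ethyl]-2H-pyran-3-yl}propane-1,2-dione; 5 2-methoxy-6-methyl-4-(triisopropylsilyloxy)benzoyl chloride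
Product: 15 3-oxo-3-{6-[(E)-prop-1-enyl]-4-[2-(triethylsilyloxy)ethyl]-2H-pyran-3-yl}prop-1-en-2-yl 2-methoxy-6-methyl-4-(triisopropylsilyloxy)benzoate
Conditions: Et3N, DMAP (cat.), THF/DMPU, 0 °C to rt
Reagents that add atoms: none
Why: O-Acylation of the diketone enolate (the methyl group is its only α-position) by the aroyl chloride is the established entry to 1-acylvinyl arenecarboxylates from 1,2-diketones, and it makes the ester C–O bond of the future tertiary centre at an unhindered sp2 oxygen.

Step 11
Reactants: 15 3-oxo-3-{6-[(E)-prop-1-enyl]-4-[2-(triethylsilyloxy)ethyl]-2H-pyran-3-yl}prop-1-en-2-yl 2-methoxy-6-methyl-4-(triisopropylsilyloxy)benzoate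
Product: 16 3-{4-(2-hydroxyethyl)-6-[(E)-prop-1-enyl]-2H-pyran-3-yl}-3-oxoprop-1-en-2-yl 2-methoxy-6-methyl-4-(triisopropylsilyloxy)benzoate
Conditions: HF·pyridine, pyridine, THF, 0 °C
Reagents that add atoms: none
Why: Selective desilylation: under buffered acidic fluoride the primary triethylsilyl ether should cleave much faster than the aryl triisopropylsilyl ether, and the hindered enol ester is not touched.

Step 12
Reactants: 16 3-{4-(2-hydroxyethyl)-6-[(E)-prop-1-enyl]-2H-pyran-3-yl}-3-oxoprop-1-en-2-yl 2-methoxy-6-methyl-4-(triisopropylsilyloxy)benzoate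
Product: 17 3-oxo-3-{4-(2-oxoethyl)-6-[(E)-prop-1-enyl]-2H-pyran-3-yl}prop-1-en-2-yl 2-methoxy-6-methyl-4-(triisopropylsilyloxy)benzoate
Conditions: Dess–Martin periodinane, NaHCO3, CH2Cl2, 0 °C; used at once
Reagents that add atoms: none
Why: Dess–Martin oxidation under buffered, non-enolising conditions should give the β,γ-unsaturated aldehyde without shifting the C4a=C8a double bond.

Step 13
Reactants: 17 3-oxo-3-{4-(2-oxoethyl)-6-[(E)-prop-1-enyl]-2H-pyran-3-yl}prop-1-en-2-yl 2-methoxy-6-methyl-4-(triisopropylsilyloxy)benzoate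
Product: 19 (6S,7R)-6-hydroxy-7-methyl-8-oxo-3-[(E)-prop-1-enyl]-5,6,7,8-tetrahydro-1H-isochromen-7-yl 2-methoxy-6-methyl-4-(triisopropylsilyloxy)benzoate, via silyl aldolate 18 (not isolated)
Conditions: Cu(OAc)2·H2O (5 mol%), DTBM-SEGPHOS (5.5 mol%, enantiomer as required for the 6S,7R product), (EtO)2MeSiH (1.5 equiv), toluene/THF, −40 to −10 °C; then 1 M aq. HCl, THF, 0 °C
Reagents that add atoms: none
Why: Proposed new method: a bisphosphine-ligated monovalent copper hydride should add hydride to the unhindered CH2 terminus of the s-cis 2-aroyloxy enone, giving without base the O-bound (Z)-enolate C7=C8 with the new methyl group cis to O–Cu; this adds to the tethered aldehyde C6 and is turned over by Si–H/Cu–O exchange to silyl ether 18, and the closest known reaction types are the CuH-catalysed enantioselective reductive aldol cyclisations of enoates and enones onto tethered ketones and the intermolecular reductive aldol of acrylates with aldehydes, here extended to an α-acyloxy enone donor, an aldehyde acceptor and a ring ketone enolate. Ring B closes in the 6-(enolendo)-exo-trig mode. The relative configuration should follow from the enolate geometry and a closed transition state in which O6 and O8 are bridged by the copper centre, which places the substituent cis to O8 (the methyl group) cis to the C6 oxygen, so that the hydroxyl ends up trans to the aroyloxy group as the target requires. The absolute configuration at C6 and C7 is set in the same event by the ligand, which differentiates the enantiotopic faces of the planar enolate; the sense of induction cannot be predicted with confidence and is to be established on a first run, both ligand antipodes being equally available. The step needs conjugate hydride delivery to the enone before aldehyde reduction, no reduction of the ring dienone and no acyl shift from O7 to O8 or O6; these are secured respectively by the free methylene terminus with fast intramolecular trapping, by the tetrasubstituted C4a and the oxygen-bearing C3, and by the 2,6-disubstituted aroyl group.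

Step 14
Reactants: 19 (6S,7R)-6-hydroxy-7-methyl-8-oxo-3-[(E)-prop-1-enyl]-5,6,7,8-tetrahydro-1H-isochromen-7-yl 2-methoxy-6-methyl-4-(triisopropylsilyloxy)benzoate
Product: 20 (6S,7R)-6-hydroxy-7-methyl-8-oxo-3-[(E)-prop-1-enyl]-5,6,7,8-tetrahydro-1H-isochromen-7-yl 4-hydroxy-2-methoxy-6-methylbenzoate
Conditions: Bu4NF, AcOH (1:1), THF, 0 °C
Reagents that add atoms: none
Why: Fluoride desilylation of the aryl silyl ether, buffered with acetic acid so that the β-hydroxy ketone should undergo neither retro-aldol cleavage nor acyl migration.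

**Compound list**

1 | 2,4-dihydroxy-6-methylbenzaldehyde | Cc1cc(O)cc(O)c1C=O | starting material
2 | 2-hydroxy-6-methyl-4-(triisopropylsilyloxy)benzaldehyde | Cc1cc(O[Si](C(C)C)(C(C)C)C(C)C)cc(O)c1C=O | intermediate
3 | 2-methoxy-6-methyl-4-(triisopropylsilyloxy)benzaldehyde | Cc1cc(O[Si](C(C)C)(C(C)C)C(C)C)cc(OC)c1C=O | intermediate
4 | 2-methoxy-6-methyl-4-(triisopropylsilyloxy)benzoic acid | Cc1cc(O[Si](C(C)C)(C(C)C)C(C)C)cc(OC)c1C(=O)O | intermediate
5 | 2-methoxy-6-methyl-4-(triisopropylsilyloxy)benzoyl chloride | Cc1cc(O[Si](C(C)C)(C(C)C)C(C)C)cc(OC)c1C(=O)Cl | intermediate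
6 | dihydro-2H-pyran-2,4(3H)-dione | O=C1CCOC(=O)C1 | starting material
7 | N-[(4-chloro-2-oxo-5,6-dihydro-2H-pyran-3-yl)methylidene]-N-methylmethanaminium chloride | C[N+](C)=CC1=C(Cl)CCOC1=O.[Cl-] | intermediate (not isolated)
8 | 4-chloro-2-oxo-5,6-dihydro-2H-pyran-3-carbaldehyde | O=CC1=C(Cl)CCOC1=O | intermediate
9 | (E)-pent-3-en-1-yne | C/C=C/C#C | starting material
10 | 2-oxo-4-[(E)-pent-3-en-1-ynyl]-5,6-dihydro-2H-pyran-3-carbaldehyde | C/C=C/C#CC1=C(C=O)C(=O)OCC1 | intermediate
11 | 6-[(E)-prop-1-enyl]-3,4-dihydro-1H,8H-pyrano[3,4-c]pyran-1-one | C/C=C/C1=CC2=C(CO1)C(=O)OCC2 | intermediate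
12 | 2-ethoxy-1-{4-(2-hydroxyethyl)-6-[(E)-prop-1-enyl]-2H-pyran-3-yl}prop-2-en-1-one | C/C=C/C1=CC(CCO)=C(CO1)C(=O)C(=C)OCC | intermediate (not isolated)
13 | 1-{4-(2-hydroxyethyl)-6-[(E)-prop-1-enyl]-2H-pyran-3-yl}propane-1,2-dione | C/C=C/C1=CC(CCO)=C(CO1)C(=O)C(C)=O | intermediate
14 | 1-{6-[(E)-prop-1-enyl]-4-[2-(triethylsilyloxy)ethyl]-2H-pyran-3-yl}propane-1,2-dione | C/C=C/C1=CC(CCO[Si](CC)(CC)CC)=C(CO1)C(=O)C(C)=O | intermediate
15 | 3-oxo-3-{6-[(E)-prop-1-enyl]-4-[2-(triethylsilyloxy)ethyl]-2H-pyran-3-yl}prop-1-en-2-yl 2-methoxy-6-methyl-4-(triisopropylsilyloxy)benzoate | C/C=C/C1=CC(CCO[Si](CC)(CC)CC)=C(CO1)C(=O)C(=C)OC(=O)c1c(C)cc(O[Si](C(C)C)(C(C)C)C(C)C)cc1OC | intermediate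
16 | 3-{4-(2-hydroxyethyl)-6-[(E)-prop-1-enyl]-2H-pyran-3-yl}-3-oxoprop-1-en-2-yl 2-methoxy-6-methyl-4-(triisopropylsilyloxy)benzoate | C/C=C/C1=CC(CCO)=C(CO1)C(=O)C(=C)OC(=O)c1c(C)cc(O[Si](C(C)C)(C(C)C)C(C)C)cc1OC | intermediate
17 | 3-oxo-3-{4-(2-oxoethyl)-6-[(E)-prop-1-enyl]-2H-pyran-3-yl}prop-1-en-2-yl 2-methoxy-6-methyl-4-(triisopropylsilyloxy)benzoate | C/C=C/C1=CC(CC=O)=C(CO1)C(=O)C(=C)OC(=O)c1c(C)cc(O[Si](C(C)C)(C(C)C)C(C)C)cc1OC | intermediate
18 | (6S,7R)-6-[diethoxy(methyl)silyloxy]-7-methyl-8-oxo-3-[(E)-prop-1-enyl]-5,6,7,8-tetrahydro-1H-isochromen-7-yl 2-methoxy-6-methyl-4-(triisopropylsilyloxy)benzoate | C/C=C/C1=CC2=C(CO1)C(=O)[C@](C)(OC(=O)c1c(C)cc(O[Si](C(C)C)(C(C)C)C(C)C)cc1OC)[C@@H](O[Si](C)(OCC)OCC)C2 | intermediate (not isolated)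
19 | (6S,7R)-6-hydroxy-7-methyl-8-oxo-3-[(E)-prop-1-enyl]-5,6,7,8-tetrahydro-1H-isochromen-7-yl 2-methoxy-6-methyl-4-(triisopropylsilyloxy)benzoate | C/C=C/C1=CC2=C(CO1)C(=O)[C@](C)(OC(=O)c1c(C)cc(O[Si](C(C)C)(C(C)C)C(C)C)cc1OC)[C@@H](O)C2 | intermediate
20 | (6S,7R)-6-hydroxy-7-methyl-8-oxo-3-[(E)-prop-1-enyl]-5,6,7,8-tetrahydro-1H-isochromen-7-yl 4-hydroxy-2-methoxy-6-methylbenzoate | C/C=C/C1=CC2=C(CO1)C(=O)[C@](C)(OC(=O)c1c(C)cc(O)cc1OC)[C@@H](O)C2 | target

**Step count and risks**

Total step count: 14. Longest linear sequence: 10 steps (steps 5 to 14); the aroyl chloride branch (steps 1 to 4) joins at step 10.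

Steps most likely to fail:

1. Step 13, which bears the proposed new method. Aldehyde reduction may outrun hydrocupration of the enone, the ligand may discriminate the enolate faces poorly, or an open transition state may lead to the cis diastereomer. The fallback for step 13 closes the same C6–C7 bond by an enantioselective intramolecular crossed benzoin reaction, which is known chemistry; it sets out from 13 and comes back to the route at 19. Dess–Martin oxidation of 13 should give the diketone aldehyde F1. A chiral aminoindanol-derived triazolium salt with a weak amine base should then close the six-membered ring by attack of the C6 acyl anion equivalent on the acetyl carbonyl C7 and give the tertiary ketol F2. Hydroxyl-directed reduction of the C6 ketone with Me4NBH(OAc)3 should deliver hydride cis to the C7 oxygen and give the trans-diol F3. The secondary alcohol is silylated with TESOTf and 2,6-lutidine to the triethylsilyl ether F4, the tertiary alcohol is acylated with 5 (LiN(SiMe3)2, THF) to the protected ester F5, and HF·pyridine removes the triethylsilyl group from F5 to come back to the route at 19.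

2. Step 8. The organolithium may add twice, may deprotonate the lactone at C5, or the acid may open the pyran or leave the diketone tied up as a hemiketal. The fallback for step 8 controls mono-addition through a Weinreb amide; it sets out from 11 and comes back to the route at 13. Me(MeO)NH·HCl with i-PrMgCl should open the lactone to the hydroxy Weinreb amide F6, TESCl and imidazole should give its silyl ether F7, and 1-ethoxyvinyllithium should add once to give the ethoxyvinyl ketone F8. Dilute aqueous acid then removes both the enol ether and the silyl ether from F8 and returns to the route at 13.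

3. Step 10. The hindered, electron-rich aroyl chloride may acylate the diketone enolate too slowly, so that C-acylation or self-condensation of the diketone takes over. The fallback for step 10 reverses the polarity of the ester C–O bond formation; it sets out from 11 and comes back to the route at 15. Chloromethyllithium (ICH2Cl, MeLi·LiBr, THF, −78 °C) should open the lactone to the chloromethyl ketone F9, TESCl and imidazole should give its silyl ether F10, and acid 4 with i-Pr2NEt and catalytic NaI should displace chloride to give the acyloxymethyl ketone F11. α-Methylenation of F11 with paraformaldehyde and diisopropylammonium trifluoroacetate in THF then returns to the route at 15.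

Further compounds

F1 | step 13 | {3-(2-oxopropanoyl)-6-[(E)-prop-1-enyl]-2H-pyran-4-yl}acetaldehyde | C/C=C/C1=CC(CC=O)=C(CO1)C(=O)C(C)=O
F2 | step 13 | (7R)-7-hydroxy-7-methyl-3-[(E)-prop-1-enyl]-1H-isochromene-6,8(5H,7H)-dione | C/C=C/C1=CC2=C(CO1)C(=O)[C@](C)(O)C(=O)C2
F3 | step 13 | (6S,7R)-6,7-dihydroxy-7-methyl-3-[(E)-prop-1-enyl]-6,7-dihydro-1H-isochromen-8(5H)-one | C/C=C/C1=CC2=C(CO1)C(=O)[C@](C)(O)[C@@H](O)C2
F4 | step 13 | (6S,7R)-7-hydroxy-7-methyl-3-[(E)-prop-1-enyl]-6-(triethylsilyloxy)-6,7-dihydro-1H-isochromen-8(5H)-one | C/C=C/C1=CC2=C(CO1)C(=O)[C@](C)(O)[C@@H](O[Si](CC)(CC)CC)C2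
F5 | step 13 | (6S,7R)-7-methyl-8-oxo-3-[(E)-prop-1-enyl]-6-(triethylsilyloxy)-5,6,7,8-tetrahydro-1H-isochromen-7-yl 2-methoxy-6-methyl-4-(triisopropylsilyloxy)benzoate | C/C=C/C1=CC2=C(CO1)C(=O)[C@](C)(OC(=O)c1c(C)cc(O[Si](C(C)C)(C(C)C)C(C)C)cc1OC)[C@@H](O[Si](CC)(CC)CC)C2
F6 | step 8 | 4-(2-hydroxyethyl)-N-methoxy-N-methyl-6-[(E)-prop-1-enyl]-2H-pyran-3-carboxamide | C/C=C/C1=CC(CCO)=C(CO1)C(=O)N(C)OC
F7 | step 8 | N-methoxy-N-methyl-6-[(E)-prop-1-enyl]-4-[2-(triethylsilyloxy)ethyl]-2H-pyran-3-carboxamide | C/C=C/C1=CC(CCO[Si](CC)(CC)CC)=C(CO1)C(=O)N(C)OC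
F8 | step 8 | 2-ethoxy-1-{6-[(E)-prop-1-enyl]-4-[2-(triethylsilyloxy)ethyl]-2H-pyran-3-yl}prop-2-en-1-one | C/C=C/C1=CC(CCO[Si](CC)(CC)CC)=C(CO1)C(=O)C(=C)OCC
F9 | step 10 | 2-chloro-1-{4-(2-hydroxyethyl)-6-[(E)-prop-1-enyl]-2H-pyran-3-yl}ethanone | C/C=C/C1=CC(CCO)=C(CO1)C(=O)CCl
F10 | step 10 | 2-chloro-1-{6-[(E)-prop-1-enyl]-4-[2-(triethylsilyloxy)ethyl]-2H-pyran-3-yl}ethanone | C/C=C/C1=CC(CCO[Si](CC)(CC)CC)=C(CO1)C(=O)CCl
F11 | step 10 | 2-oxo-2-{6-[(E)-prop-1-enyl]-4-[2-(triethylsilyloxy)ethyl]-2H-pyran-3-yl}ethyl 2-methoxy-6-methyl-4-(triisopropylsilyloxy)benzoate | C/C=C/C1=CC(CCO[Si](CC)(CC)CC)=C(CO1)C(=O)COC(=O)c1c(C)cc(O[Si](C(C)C)(C(C)C)C(C)C)cc1OC
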